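**Plan**

- Retrosynthesis: the C2–Br and C3–Br bonds are cut first (late electrophilic bromination of the pyrrole ring of 5,6-dibromoindole), then the benzene ring is cut at C3a–C4 and C7–C7a.
- Enabling feature: C4–C5(Br)–C6(Br)–C7 of the benzo ring is a butadiene brominated on its two inner carbons, which is the carbon frame of 3,4-dibromothiophene. The C3a–C7a bond shared by the two rings, with N1 on C7a, is the enamide C=C of an N-acyl-2-pyrroline.
- Forward: the five-membered N ring is bought as N-Boc-2-pyrroline. The six-membered ring is closed onto it by Diels–Alder addition of 3,4-dibromothiophene 1,1-dioxide with loss of SO2. The new ring is aromatised with DDQ, Boc is removed, the indoline is dehydrogenated to the indole, and C3 then C2 are brominated.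
- Stereochemistry: the target has no stereocentre. The cis ring fusion from the suprafacial cycloaddition is racemic and is erased on aromatisation.

Key step: step 2

Remark: the target is achiral, so the single structure given needs no asymmetric step.

**Route**

Step 1
Reactants: 1 3,4-dibromothiophene
Product: 3 3,4-dibromothiophene 1,1-dioxide, via 3,4-dibromothiophene 1-oxide 2 (not isolated)
Conditions: CF3CO3H [(CF3CO)2O, 50% aq H2O2], CH2Cl2, 0 °C → rt
Reagents that add atoms: trifluoroperacetic acid, O=C(OO)C(F)(F)F, made in the flask from hydrogen peroxide, OO, and trifluoroacetic anhydride, O=C(OC(=O)C(F)(F)F)C(F)(F)F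
Why: Peracid S-oxidation: trifluoroperacetic acid is electrophilic enough to oxidise the weakly nucleophilic sulfur of a dihalothiophene, sulfoxide 2 should be oxidised again faster than it dimerises, and the 3,4-dibromo pattern should make the non-aromatic sulfone 3 isolable.

Step 2
Reactants: 3 3,4-dibromothiophene 1,1-dioxide; 4 tert-butyl 2,3-dihydro-1H-pyrrole-1-carboxylate (N-Boc-2-pyrroline)
Product: 6 tert-butyl cis-5,6-dibromo-2,3,3a,7a-tetrahydro-1H-indole-1-carboxylate (racemic), via bridged sulfone cycloadduct 5 (not isolated)
Conditions: 4 (3 equiv), 2,6-di-tert-butylpyridine (10 mol%), PhMe, 85 °C, slow addition of 3, N2 sweep; excess 4 removed in vacuo, crude 6 taken on at once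
Reagents that add atoms: none
Why: The non-aromatic, electron-poor sulfone 3 serves as the 4π partner of the electron-rich enecarbamate C=C of 4 in a concerted inverse-electron-demand Diels–Alder reaction, and the 7-thiabicyclo[2.2.1]heptene 7,7-dioxide 5 then ejects SO2 in an allowed cheletropic step to leave the 1,3-diene 6 with bromine on both inner carbons. The closest known reaction type is the annulation of halogenated thiophene 1,1-dioxides with alkenes, enol ethers and enamines. The carbocycle closes as a [4+2] annulation onto the preformed five-membered ring, C3a–C4 and C7–C7a forming in one suprafacial event, while the sulfur-bridged ring of 5 is only transient. C3a and C7a are set cis because both bonds form on one face of the cyclic Z-alkene; the endo/exo outcome and the two bridgehead centres of 5 vanish with SO2, and the cis centres themselves are erased in step 3. The step needs chemoselectivity for cross- over self-cycloaddition of 3 and no regiocontrol: the nitrogen donor raises the HOMO of 4, the sulfone is kept dilute against excess 4, and the mirror symmetry of 3 makes both orientations identical so that bromine can only end up at C5 and C6. The hindered pyridine and the N2 sweep keep SO2-derived acid from ionising the allylic C7a–N bond, and H3a lies on the face opposite to nitrogen, so a thermal syn-elimination has no cyclic transition state.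

Step 3
Reactants: 6 tert-butyl cis-5,6-dibromo-2,3,3a,7a-tetrahydro-1H-indole-1-carboxylate
Product: 7 tert-butyl 5,6-dibromoindoline-1-carboxylate
Conditions: DDQ (1.1 equiv), PhMe, 0 °C → rt
Reagents that add atoms: none
Why: DDQ dehydrogenation of a 1,3-cyclohexadiene to an arene: hydride is taken from the allylic, nitrogen-bearing C7a–H (or from C3a–H) and a proton from the neighbouring ring-fusion carbon, benzene resonance drives the reaction at or below rt, the hydroquinone precipitates from toluene so little acid reaches the C7a–N bond, and the carbamate and aryl bromides are inert.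

Step 4
Reactants: 7 tert-butyl 5,6-dibromoindoline-1-carboxylate
Product: 9 5,6-dibromoindoline, via 5,6-dibromoindoline-1-carboxylic acid 8 (not isolated)
Conditions: TFA, CH2Cl2, 0 °C → rt; aq NaHCO3
Reagents that add atoms: none
Why: Acidolysis of a tert-butyl carbamate (Boc removal): loss of the tert-butyl cation as isobutene gives carbamic acid 8, which decarboxylates, while the protonated, doubly brominated indoline is too deactivated to be tert-butylated and the aryl bromides are untouched.

Step 5
Reactants: 9 5,6-dibromoindoline
Product: 10 5,6-dibromo-1H-indole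
Conditions: DDQ (1.05 equiv), 1,4-dioxane, rt
Reagents that add atoms: none
Why: Quinone dehydrogenation of an indoline to an indole: nitrogen-assisted hydride abstraction from C2 followed by tautomerisation creates the aromatic pyrrole ring, and the electron-poor dibromoindole should resist further oxidation.

Step 6
Reactants: 10 5,6-dibromo-1H-indole
Product: 12 2,3,5,6-tetrabromo-1H-indole, via 3,5,6-tribromo-1H-indole 11 (not isolated)
Conditions: NBS (2.1 equiv, two portions), SiO2, CH2Cl2, 0 °C → rt, dark
Reagents that add atoms: N-bromosuccinimide, O=C1CCC(=O)N1Br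
Why: Electrophilic aromatic bromination of an indole with NBS: C3 reacts first to give 11, the second equivalent brominates C2 of the 3-bromoindole, and the two bromines already on the benzo ring deactivate C4 and C7 so that only the pyrrole carbons react.

**Compound list**

1 | 3,4-dibromothiophene | Brc1cscc1Br | starting material
2 | 3,4-dibromothiophene 1-oxide | O=S1C=C(Br)C(Br)=C1 | intermediate (not isolated)
3 | 3,4-dibromothiophene 1,1-dioxide | O=S1(=O)C=C(Br)C(Br)=C1 | intermediate
4 | tert-butyl 2,3-dihydro-1H-pyrrole-1-carboxylate (N-Boc-2-pyrroline) | CC(C)(C)OC(=O)N1CCC=C1 | starting material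
5 | tert-butyl 5,6-dibromo-2,3,3a,4,7,7a-hexahydro-4,7-epithioindole-1-carboxylate 8,8-dioxide (SO2 bridging C4 and C7, cis ring fusion, pyrrolidine ring anti to the SO2 bridge as drawn, racemic) | CC(C)(C)OC(=O)N1CC[C@H]2[C@@H]1[C@H]1C(Br)=C(Br)[C@@H]2S1(=O)=O | intermediate (not isolated)
6 | tert-butyl cis-5,6-dibromo-2,3,3a,7a-tetrahydro-1H-indole-1-carboxylate (H3a and H7a on the same face, racemic, one enantiomer drawn) | CC(C)(C)OC(=O)N1CC[C@@H]2C=C(Br)C(Br)=C[C@H]12 | intermediate
7 | tert-butyl 5,6-dibromoindoline-1-carboxylate | CC(C)(C)OC(=O)N1CCc2cc(Br)c(Br)cc21 | intermediate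
8 | 5,6-dibromoindoline-1-carboxylic acid | OC(=O)N1CCc2cc(Br)c(Br)cc21 | intermediate (not isolated)
9 | 5,6-dibromoindoline | Brc1cc2CCNc2cc1Br | intermediate
10 | 5,6-dibromo-1H-indole | Brc1cc2cc[nH]c2cc1Br | intermediate
11 | 3,5,6-tribromo-1H-indole | Brc1cc2[nH]cc(Br)c2cc1Br | intermediate (not isolated)
12 | 2,3,5,6-tetrabromo-1H-indole | Brc1cc2[nH]c(Br)c(Br)c2cc1Br | target

**Count and risks**

Total step count: 6. Longest linear sequence: 6 steps (from 1; 4 is bought and enters at step 2).

Step 2 (most likely to fail). Self-cycloaddition of the sulfone may outrun the cross reaction, or the enecarbamate may oligomerise under SO2-derived acid. The fallback sets out from 3 and moves the dienophile to the lactam oxidation level, so that it is more electron-rich and the adduct aromatises by elimination instead of oxidation. Commercial tert-butyl 2-oxopyrrolidine-1-carboxylate is O-silylated (TBSOTf, Et3N, CH2Cl2, 0 °C) to the ketene N,O-acetal tert-butyl 5-[(tert-butyldimethylsilyl)oxy]-2,3-dihydro-1H-pyrrole-1-carboxylate F1. Heating F1 with 3 (PhMe, 60 °C, N2 sweep) should give the bridged sulfone tert-butyl 5,6-dibromo-7a-[(tert-butyldimethylsilyl)oxy]-2,3,3a,4,7,7a-hexahydro-4,7-epithioindole-1-carboxylate 8,8-dioxide F2. Loss of SO2 from F2 then gives tert-butyl cis-5,6-dibromo-7a-[(tert-butyldimethylsilyl)oxy]-2,3,3a,7a-tetrahydro-1H-indole-1-carboxylate F3. On contact with PPTS, F3 should ionise at C7a–O to the N-acyliminium (arenium) ion and lose silanol and H3a. The fallback comes back to the route at 7, and step 3 is no longer needed.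

Step 3. The allylic C7a–N bond may ionise under the acidity of the hydroquinone, so that the ring aromatises by opening instead of by dehydrogenation; DDQ may also add to the diene. The fallback sets out from 6 and turns this side reaction into the route. TFA in CH2Cl2 completes the ring opening to tert-butyl [2-(3,4-dibromophenyl)ethyl]carbamate F4 and removes its Boc group to give 2-(3,4-dibromophenyl)ethan-1-amine F5. Acylation with picolinic acid (EDC, HOBt, CH2Cl2) gives N-[2-(3,4-dibromophenyl)ethyl]pyridine-2-carboxamide F6. Picolinamide-directed intramolecular C–H amination (Pd(OAc)2 cat., PhI(OAc)2, PhMe, 60 °C) should close the C–N bond at the unhindered ortho position, giving (5,6-dibromo-2,3-dihydro-1H-indol-1-yl)(pyridin-2-yl)methanone F7; the Pd(II)/Pd(IV) cycle leaves the aryl bromides alone. Hydrolysis of the amide (NaOH, EtOH, reflux) brings the fallback back to the route at 9.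

Step 6. Water may intercept the brominated intermediates and lead to oxindoles, the second bromination at C2 may stall, or the N–H dibromoindole may decompose in the acidic medium. The fallback sets out from 10 and replaces the second electrophilic bromination by directed metalation. N-Sulfonylation (PhSO2Cl, NaH, THF) gives 5,6-dibromo-1-(phenylsulfonyl)-1H-indole F8. Bromination at C3 (Br2, DMF) gives 3,5,6-tribromo-1-(phenylsulfonyl)-1H-indole F9. Deprotonation at C2 (LDA, THF, −78 °C) and quenching with 1,2-dibromo-1,1,2,2-tetrachloroethane gives 2,3,5,6-tetrabromo-1-(phenylsulfonyl)-1H-indole F10. Cleavage of the sulfonamide (NaOH, MeOH/THF, rt) brings the fallback back to the route at 12.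

**Further compounds**

F1 | step 2 | tert-butyl 5-[(tert-butyldimethylsilyl)oxy]-2,3-dihydro-1H-pyrrole-1-carboxylate | CC(C)(C)OC(=O)N1CCC=C1O[Si](C)(C)C(C)(C)C
F2 | step 2 | tert-butyl 5,6-dibromo-7a-[(tert-butyldimethylsilyl)oxy]-2,3,3a,4,7,7a-hexahydro-4,7-epithioindole-1-carboxylate 8,8-dioxide (racemic, one diastereomer drawn) | CC(C)(C)OC(=O)N1CC[C@H]2[C@]1(O[Si](C)(C)C(C)(C)C)[C@H]1C(Br)=C(Br)[C@@H]2S1(=O)=O
F3 | step 2 | tert-butyl cis-5,6-dibromo-7a-[(tert-butyldimethylsilyl)oxy]-2,3,3a,7a-tetrahydro-1H-indole-1-carboxylate (racemic) | CC(C)(C)OC(=O)N1CC[C@@H]2C=C(Br)C(Br)=C[C@]12O[Si](C)(C)C(C)(C)C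
F4 | step 3 | tert-butyl [2-(3,4-dibromophenyl)ethyl]carbamate | CC(C)(C)OC(=O)NCCc1ccc(Br)c(Br)c1
F5 | step 3 | 2-(3,4-dibromophenyl)ethan-1-amine | NCCc1ccc(Br)c(Br)c1
F6 | step 3 | N-[2-(3,4-dibromophenyl)ethyl]pyridine-2-carboxamide | O=C(NCCc1ccc(Br)c(Br)c1)c1ccccn1
F7 | step 3 | (5,6-dibromo-2,3-dihydro-1H-indol-1-yl)(pyridin-2-yl)methanone | O=C(c1ccccn1)N1CCc2cc(Br)c(Br)cc21
F8 | step 6 | 5,6-dibromo-1-(phenylsulfonyl)-1H-indole | O=S(=O)(c1ccccc1)n1ccc2cc(Br)c(Br)cc21
F9 | step 6 | 3,5,6-tribromo-1-(phenylsulfonyl)-1H-indole | O=S(=O)(c1ccccc1)n1cc(Br)c2cc(Br)c(Br)cc21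
F10 | step 6 | 2,3,5,6-tetrabromo-1-(phenylsulfonyl)-1H-indole | O=S(=O)(c1ccccc1)n1c(Br)c(Br)c2cc(Br)c(Br)cc21
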